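**Retrosynthetic overview**
1. Target 30 comes from dimethyl agathate 27. A ligand-controlled β-borylation/oxidation of the enoate sets C13, and both methyl esters are then cleaved.
2. 27 comes from the bicyclo[3.1.0]hexane ester 25 by the key ring expansion. The ring-fusion cyclopropane bond C4–C10 breaks, the five-membered ring becomes ring A, the allylsilane closes ring B (C9–C10), and C4 is methylated in the same flask.
3. 25 comes from the acyclic α-diazo ester 24 by enantioselective intramolecular cyclopropanation, which stores the absolute configuration at C5 and C10.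
4. 24 comes from chloro-triene ester 19 and methyl acetoacetate. 19 is assembled from 5-chloropent-1-yne, oxirane, 2,3-dihydrofuran, ICH2SiMe3 and methyl but-2-ynoate by carbometalation and a cuprate 1,2-metallate shift.
5. Ring order: the cyclopropane and cyclopentane form first (step 8), then rings A and B form together (step 9).

Assumption: labdane numbering (C1–C20) locates atoms throughout, and the catalyst antipodes named in steps 8 and 10 are taken to give the configurations drawn; if the sense is opposite, the mirror-image ligand is used.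

**Step 1**
Reactants: 1 5-chloropent-1-yne; 2 oxirane
Product: 5 (E)-7-chloro-4-methylhept-3-en-1-ol, via alkenylalane 3 (not isolated), via lithium alanate 4 (not isolated)
Conditions: AlMe3, Cp2ZrCl2 (20 mol %), CH2Cl2, 0 → 23 °C; volatiles off; n-BuLi, hexane/THF, −78 °C; 2, −78 → 0 °C; aq. HCl
Reagents that add atoms: trimethylaluminium, C[Al](C)C
Why: Negishi zirconium-catalysed methylalumination adds Me (to the internal carbon) and Al syn, and the alanate opens oxirane with retention at the alkenyl carbon, which fixes the E geometry of C5=C10; the chloropropyl arm is trans to Al and cannot cyclise.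

**Step 2**
Reactants: 5 (E)-7-chloro-4-methylhept-3-en-1-ol
Product: 6 (E)-7-chloro-1-iodo-4-methylhept-3-ene
Conditions: PPh3, I2, imidazole, CH2Cl2, 0 °C
Reagents that add atoms: iodine, II
Why: Appel-type iodination is an SN2 displacement of the oxyphosphonium group at a primary carbon; the alkene and the alkyl chloride are untouched and no stereocentre is involved.

**Step 3**
Reactants: 6 (E)-7-chloro-1-iodo-4-methylhept-3-ene; 7 2,3-dihydrofuran; 8 (iodomethyl)trimethylsilane
Product: 13 (3Z,7E)-11-chloro-8-methyl-4-[(trimethylsilyl)methyl]undeca-3,7-dien-1-ol, via 5-lithio-2,3-dihydrofuran 9 (not isolated), via alkyllithium 10 (not isolated), via mixed cuprate 11 (not isolated), via alkenylcopper alkoxide 12 (not isolated)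
Conditions: 7, t-BuLi, THF, −78 → 0 °C; separately 6, t-BuLi (2 equiv), Et2O/pentane, −78 °C, then CuBr·SMe2, −78 → −30 °C; combine, −30 → 23 °C; 8, HMPA, 23 °C; aq. NH4Cl
Reagents that add atoms: none
Why: In this 1,2-metallate rearrangement of an α-alkoxyalkenyl cuprate (Kocienski type), the alkyl group of 11 shifts from copper to the ring carbon with inversion as the C–O bond breaks, so it ends trans to the CH2CH2OLi arm, and 12 is alkylated by 8 with retention, which fixes the allylsilane geometry (C7 trans to C11).

**Step 4**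
Reactants: 13 (3Z,7E)-11-chloro-8-methyl-4-[(trimethylsilyl)methyl]undeca-3,7-dien-1-ol
Product: 14 (3Z,7E)-11-chloro-1-iodo-8-methyl-4-[(trimethylsilyl)methyl]undeca-3,7-diene
Conditions: PPh3, I2, imidazole (phosphonium salt preformed), CH2Cl2, 0 °C
Reagents that add atoms: iodine, II
Why: Appel-type iodination at the primary alcohol; preforming the phosphonium iodide leaves no free iodine and the imidazole buffer prevents desilylation of the allylsilane.

**Step 5**
Reactants: 14 (3Z,7E)-11-chloro-1-iodo-8-methyl-4-[(trimethylsilyl)methyl]undeca-3,7-diene; 15 methyl but-2-ynoate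
Product: 19 methyl (2E,6Z,10E)-14-chloro-3,11-dimethyl-7-[(trimethylsilyl)methyl]tetradeca-2,6,10-trienoate, via alkyllithium 16 (not isolated), via alkylcopper 17 (not isolated), via alkenylcopper adduct 18 (not isolated)
Conditions: t-BuLi (2 equiv), Et2O/pentane, −78 °C; CuBr·SMe2, THF/Me2S, −78 → −45 °C; 15, −78 °C; MeOH, −78 °C
Reagents that add atoms: none
Why: In this syn-carbocupration of an alkynoate the alkyl group adds to the β-carbon, and 18 holds its geometry at −78 °C and is protonated with retention, which gives the 2E enoate (C12 trans to C15).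

**Step 6**
Reactants: 19 methyl (2E,6Z,10E)-14-chloro-3,11-dimethyl-7-[(trimethylsilyl)methyl]tetradeca-2,6,10-trienoate; 20 methyl acetoacetate
Product: 23 dimethyl (2E,6Z,10E)-15-acetyl-3,11-dimethyl-7-[(trimethylsilyl)methyl]hexadeca-2,6,10-trienedioate (racemic at C15 of this name), via sodium enolate 21 (not isolated), via iodide 22 (not isolated)
Conditions: 20, NaH, THF/DMF, 0 °C; 19, NaI (0.2 equiv), 70 °C
Reagents that add atoms: sodium iodide, [Na+].[I-] (iodine appears only in 22)
Why: Acetoacetic ester alkylation (SN2) is speeded by in situ Finkelstein exchange; the β,β-disubstituted enoate is too hindered for Michael attack, and the new stereocentre is racemic but is erased in step 7.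

**Step 7**
Reactants: 23 dimethyl (2E,6Z,10E)-15-acetyl-3,11-dimethyl-7-[(trimethylsilyl)methyl]hexadeca-2,6,10-trienedioate
Product: 24 dimethyl (2E,6Z,10E)-15-diazo-3,11-dimethyl-7-[(trimethylsilyl)methyl]hexadeca-2,6,10-trienedioate
Conditions: 4-AcNHC6H4SO2N3, DBU, MeCN, 0 → 23 °C
Reagents that add atoms: 4-acetamidobenzenesulfonyl azide, CC(=O)Nc1ccc(cc1)S(=O)(=O)N=[N+]=[N-]
Why: In this Regitz deacylative diazo transfer the enolate attacks the azide and the adduct fragments with transfer of the acetyl group to the sulfonamide nitrogen, which leaves the α-alkyl-α-diazo ester.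

**Step 8**
Reactants: 24 dimethyl (2E,6Z,10E)-15-diazo-3,11-dimethyl-7-[(trimethylsilyl)methyl]hexadeca-2,6,10-trienedioate
Product: 25 methyl (1R,5R,6R)-6-[(3Z,7E)-9-methoxy-7-methyl-9-oxo-3-[(trimethylsilyl)methyl]nona-3,7-dien-1-yl]-5-methylbicyclo[3.1.0]hexane-1-carboxylate
Conditions: Rh2(S-PTTL)4 (0.5 mol %), hexanes/CH2Cl2, −78 °C, slow addition of 24
Reagents that add atoms: none
Why: In this intramolecular cyclopropanation by a rhodium carbene, the three-carbon tether selects the C5=C10 alkene, syn addition to the E alkene puts the C6 chain, the C10 methyl and the ester on one face, the chiral carboxylate pocket chooses the alkene face (C5, C10 and C4 of 25), and the bulky ligand at low temperature suppresses the 1,2-hydride shift to the enoate.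

**Step 9**
Reactants: 25 methyl (1R,5R,6R)-6-[(3Z,7E)-9-methoxy-7-methyl-9-oxo-3-[(trimethylsilyl)methyl]nona-3,7-dien-1-yl]-5-methylbicyclo[3.1.0]hexane-1-carboxylate
Product: 27 dimethyl agathate, dimethyl (13E)-labda-8(17),13-diene-15,19-dioate, via silyl ketene acetal 26 (not isolated)
Conditions: Me3SiNTf2 (5 mol %), 2,6-di-tert-butyl-4-methylpyridine (10 mol %), CH2Cl2, −78 → −30 °C; then Bu4N[Ph3SiF2], MeI (10 equiv), THF, −78 → 0 °C
Reagents that add atoms: iodomethane, CI
Why: Proposed new method: O-silylation of the cyclopropyl ester by the silylium catalyst polarises the bond between the acceptor carbon C4 and the fully substituted donor carbon C10 (the ring-fusion bond), so this bond breaks rather than C4–C5; the allylsilane tethered to C5 attacks C10 opposite to C4 through a chair, which enlarges the five-membered ring to ring A and closes ring B, and because the E geometry was stored in 25 the result is the trans-decalin with H5 and H9 α, Me20 β and C11 equatorial; loss of Me3Si+ from the β-silyl cation places the alkene only at C8(17) and regenerates the catalyst, so the silyl group is relayed to oxygen (26); fluoride then frees the C4 enolate, which takes MeI on the equatorial α face away from the axial C10 methyl and leaves the ester axial; the closest known reaction types are the Lewis-acid opening of acylcyclopropanes by a tethered olefin and the allylsilane-terminated cation–olefin cyclization, neither shown for a mono-ester bicyclo[3.1.0]hexane, for its ring-fusion bond, or with a catalytic silyl relay.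

**Step 10**
Reactants: 27 dimethyl agathate
Product: 29 dimethyl (13R)-13-hydroxylabd-8(17)-ene-15,19-dioate, via tertiary boronic ester 28 (not isolated)
Conditions: CuCl (3 mol %), NaOt-Bu (5 mol %), (R,S)-Josiphos (3 mol %), B2pin2, MeOH (2 equiv), THF, 23 °C; then NaBO3·4H2O, THF/H2O, 23 °C
Reagents that add atoms: bis(pinacolato)diboron, CC1(C)OB(OC1(C)C)B1OC(C)(C)C(C)(C)O1 (boryl group of 28); sodium perborate tetrahydrate, [Na+].[Na+].O[B-]1(O)OO[B-](O)(O)OO1 (hydroxyl oxygen of 29)
Why: In this enantioselective copper-boryl conjugate addition to a β,β-disubstituted enoate, the ligand alone picks the face of the E enoate because the core is remote, the unactivated C8(17) alkene does not react, and C–B oxidation goes with retention to set 13R.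

**Step 11**
Reactants: 29 dimethyl (13R)-13-hydroxylabd-8(17)-ene-15,19-dioate
Product: 30 (13R)-13-hydroxylabd-8(17)-ene-15,19-dioic acid (target)
Conditions: LiSPr (8 equiv), HMPA, 23 °C; aq. HCl
Reagents that add atoms: none
Why: Thiolate SN2 dealkylation at the methyl carbons cleaves both esters without attack at the hindered axial C19 carbonyl, and the weakly basic thiolate causes no retro-aldol reaction, dehydration or alkene shift, so no stereocentre is touched.

**Compound list**
1 | 5-chloropent-1-yne | C#CCCCCl | starting material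
2 | oxirane | C1CO1 | starting material
3 | [(E)-5-chloro-2-methylpent-1-en-1-yl]dimethylalane | C[Al](C)/C=C(\C)CCCCl | intermediate
4 | lithium butyl[(E)-5-chloro-2-methylpent-1-en-1-yl]dimethylalanate | [Li+].CCCC[Al-](C)(C)/C=C(\C)CCCCl | intermediate
5 | (E)-7-chloro-4-methylhept-3-en-1-ol | OCC/C=C(\C)CCCCl | intermediate
6 | (E)-7-chloro-1-iodo-4-methylhept-3-ene | ICC/C=C(\C)CCCCl | intermediate
7 | 2,3-dihydrofuran | C1=COCC1 | starting material
8 | (iodomethyl)trimethylsilane | C[Si](C)(C)CI | starting material
9 | 5-lithio-2,3-dihydrofuran | [Li]C1=CCCO1 | intermediate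
10 | [(E)-7-chloro-4-methylhept-3-en-1-yl]lithium | [Li]CC/C=C(\C)CCCCl | intermediate
11 | lithium [(E)-7-chloro-4-methylhept-3-en-1-yl](4,5-dihydrofuran-2-yl)cuprate | [Li+].ClCCC/C(C)=C/CC[Cu-]C1=CCCO1 | intermediate
12 | lithium (7E)-11-chloro-4-cuprio-8-methylundeca-3,7-dien-1-olate (Cu cis to the oxidoethyl arm) | [Li]OCC/C=C(/CC/C=C(\C)CCCCl)[Cu] | intermediate
13 | (3Z,7E)-11-chloro-8-methyl-4-[(trimethylsilyl)methyl]undeca-3,7-dien-1-ol | OCC/C=C(/CC/C=C(\C)CCCCl)C[Si](C)(C)C | intermediate
14 | (3Z,7E)-11-chloro-1-iodo-8-methyl-4-[(trimethylsilyl)methyl]undeca-3,7-diene | ICC/C=C(/CC/C=C(\C)CCCCl)C[Si](C)(C)C | intermediate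
15 | methyl but-2-ynoate | CC#CC(=O)OC | starting material
16 | [(3Z,7E)-11-chloro-8-methyl-4-[(trimethylsilyl)methyl]undeca-3,7-dien-1-yl]lithium | [Li]CC/C=C(/CC/C=C(\C)CCCCl)C[Si](C)(C)C | intermediate
17 | [(3Z,7E)-11-chloro-8-methyl-4-[(trimethylsilyl)methyl]undeca-3,7-dien-1-yl]copper | [Cu]CC/C=C(/CC/C=C(\C)CCCCl)C[Si](C)(C)C | intermediate
18 | methyl (6Z,10E)-14-chloro-2-cuprio-3,11-dimethyl-7-[(trimethylsilyl)methyl]tetradeca-2,6,10-trienoate (Cu cis to the long chain) | COC(=O)/C([Cu])=C(\C)CC/C=C(/CC/C=C(\C)CCCCl)C[Si](C)(C)C | intermediate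
19 | methyl (2E,6Z,10E)-14-chloro-3,11-dimethyl-7-[(trimethylsilyl)methyl]tetradeca-2,6,10-trienoate | COC(=O)/C=C(\C)CC/C=C(/CC/C=C(\C)CCCCl)C[Si](C)(C)C | intermediate
20 | methyl acetoacetate | CC(=O)CC(=O)OC | starting material
21 | sodium enolate of methyl acetoacetate | [Na+].COC(=O)C=C(C)[O-] | intermediate
22 | methyl (2E,6Z,10E)-14-iodo-3,11-dimethyl-7-[(trimethylsilyl)methyl]tetradeca-2,6,10-trienoate | COC(=O)/C=C(\C)CC/C=C(/CC/C=C(\C)CCCI)C[Si](C)(C)C | intermediate
23 | dimethyl (2E,6Z,10E)-15-acetyl-3,11-dimethyl-7-[(trimethylsilyl)methyl]hexadeca-2,6,10-trienedioate (racemic) | COC(=O)/C=C(\C)CC/C=C(/CC/C=C(\C)CCCC(C(C)=O)C(=O)OC)C[Si](C)(C)C | intermediate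
24 | dimethyl (2E,6Z,10E)-15-diazo-3,11-dimethyl-7-[(trimethylsilyl)methyl]hexadeca-2,6,10-trienedioate | COC(=O)/C=C(\C)CC/C=C(/CC/C=C(\C)CCCC(=[N+]=[N-])C(=O)OC)C[Si](C)(C)C | intermediate
25 | methyl (1R,5R,6R)-6-[(3Z,7E)-9-methoxy-7-methyl-9-oxo-3-[(trimethylsilyl)methyl]nona-3,7-dien-1-yl]-5-methylbicyclo[3.1.0]hexane-1-carboxylate | COC(=O)[C@@]12CCC[C@]1(C)[C@H]2CC/C(C[Si](C)(C)C)=C/CC/C(C)=C/C(=O)OC | intermediate
26 | methyl (13E)-19-methoxy-19-(trimethylsilyloxy)-18-norlabda-4(19),8(17),13-trien-15-oate (5α-H, 9α-H, 10β-Me) | C=C1CC[C@@H]2[C@](C)(CCCC2=C(OC)O[Si](C)(C)C)[C@H]1CC/C(C)=C/C(=O)OC | intermediate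
27 | dimethyl agathate, methyl (1S,4aR,5S,8aR)-5-[(3E)-5-methoxy-3-methyl-5-oxopent-3-en-1-yl]-1,4a-dimethyl-6-methylidenedecahydronaphthalene-1-carboxylate | C=C1CC[C@@H]2[C@](C)(CCC[C@]2(C)C(=O)OC)[C@H]1CC/C(C)=C/C(=O)OC | intermediate
28 | dimethyl (13S)-13-(4,4,5,5-tetramethyl-1,3,2-dioxaborolan-2-yl)labd-8(17)-ene-15,19-dioate | C=C1CC[C@@H]2[C@](C)(CCC[C@]2(C)C(=O)OC)[C@H]1CC[C@@](C)(B1OC(C)(C)C(C)(C)O1)CC(=O)OC | intermediate
29 | dimethyl (13R)-13-hydroxylabd-8(17)-ene-15,19-dioate | C=C1CC[C@@H]2[C@](C)(CCC[C@]2(C)C(=O)OC)[C@H]1CC[C@@](C)(O)CC(=O)OC | intermediate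
30 | (13R)-13-hydroxylabd-8(17)-ene-15,19-dioic acid, (1S,4aR,5S,8aR)-5-[(3R)-4-carboxy-3-hydroxy-3-methylbutyl]-1,4a-dimethyl-6-methylidenedecahydronaphthalene-1-carboxylic acid | C=C1CC[C@@H]2[C@](C)(CCC[C@]2(C)C(=O)O)[C@H]1CC[C@@](C)(O)CC(=O)O | target

**Totals:** 11 steps in all. The longest linear sequence is 11 steps, and no protecting groups are used.

**Steps most likely to fail**

Step 9 (the proposed new step). A single ester may not activate the cyclopropane enough, and protodesilylation or proton loss from the C10 cation may compete. The fallback sets out from 25 and comes back at 26. Iodotrimethylsilane with 2,6-di-tert-butylpyridine in CH2Cl2 at −78 °C opens the acylcyclopropane by the known homoconjugate addition of iodide at C10. This gives the tertiary iodide silyl ketene acetal F1. AgOTf in CH2Cl2 at −78 °C then ionises the C–I bond, and the allylsilane captures the cation (the known silver-assisted tert-alkylation of allylsilanes). The C5 stereocentre steers the chair closure to the trans-decalin. The 26 formed is methylated with Bu4N[Ph3SiF2] and MeI as in step 9 to give 27.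

Step 8. The 1,2-hydride shift to the Z enoate may win, or the enantioselectivity for this α-alkyl diazo ester may be too low. The fallback sets out from 24 and comes back at 25. Achiral Rh2(esp)2 in CH2Cl2 at 0 °C gives the racemate, that is 25 together with the mirror-image cyclopropane F2. The two are separated by preparative chromatography on a chiral stationary phase. This replaces catalyst control by resolution, at the cost of half the material.

Step 3. The alkylation of the alkenylcopper alkoxide 12 by 8 may be sluggish, or the mixed cuprate may transfer the wrong ligand. The fallback sets out from 6 (with 9) and comes back at 13. 5-Lithio-2,3-dihydrofuran 9 is alkylated directly with 6 in THF/HMPA to give 5-[(E)-7-chloro-4-methylhept-3-en-1-yl]-2,3-dihydrofuran F3. The enol ether C–O bond of F3 is then cross-coupled with Me3SiCH2MgCl under NiCl2(PPh3)2 catalysis in refluxing benzene/Et2O. This is a known nickel-catalysed ring opening that goes with retention, so the silylmethyl group ends cis to the hydroxyethyl arm and 13 is obtained after work-up.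

**Further compounds**
F1 | step 9 | tertiary iodide silyl ketene acetal, methyl (2E,6Z)-9-[(1S,2S)-2-iodo-6-[methoxy(trimethylsilyloxy)methylidene]-2-methylcyclohexyl]-3-methyl-7-[(trimethylsilyl)methyl]nona-2,6-dienoate | COC(O[Si](C)(C)C)=C1CCC[C@](C)(I)[C@H]1CC/C(C[Si](C)(C)C)=C/CC/C(C)=C/C(=O)OC
F2 | step 8 | mirror-image cyclopropane, methyl (1S,5S,6S)-6-[(3Z,7E)-9-methoxy-7-methyl-9-oxo-3-[(trimethylsilyl)methyl]nona-3,7-dien-1-yl]-5-methylbicyclo[3.1.0]hexane-1-carboxylate | COC(=O)[C@]12CCC[C@@]1(C)[C@@H]2CC/C(C[Si](C)(C)C)=C/CC/C(C)=C/C(=O)OC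
F3 | step 3 | 5-[(E)-7-chloro-4-methylhept-3-en-1-yl]-2,3-dihydrofuran | ClCCC/C(C)=C/CCC1=CCCO1
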